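## Structural features

The target is a C24 acid made of three parts in a row: an acetic acid arm (C1–C2) on a 1,2-dioxane (ring A: C3–C6 plus the O–O unit), a tetrahydrofuran (ring B: C7–C10 plus oxygen) bonded directly to ring A through C6–C7, and a fourteen-carbon chain (C11–C24) on C10 ending in a (17Z,19Z)-diene and a terminal vinyl group. There are four stereocentres, (3R,6R,7S,10R): C6 and C7 are adjacent and erythro, C3/C6 are trans across ring A, and C7/C10 are trans across ring B. The O–O bond is the most fragile element: metals, hydrides, phosphines and hydrogenation reduce it, and base opens it once a carbonyl sits β to it. The Z,Z-diene can isomerise, and the terminal alkene rules out late hydroboration or hydrogenation, so the peroxide must come after every organometallic step and the triene must be in place before it. The real difficulty is stereochemical: the C6/C7 pair links two rings, and the 1,4-related pairs C3/C6 and C7/C10 are separated only by methylene groups, so no centre can relay its configuration to the next. The useful feature is a hidden symmetry: if both peroxide C–O bonds are made by SN2 inversion of carbinols, C3 and C10 are oxygen-bearing carbons of the same absolute sense, and C2–C6 and C11–C7 are the same five-carbon unit X–CH2–CH(O)–CH2–CH2–CH joined head to head at C6–C7. The key step uses this: an E C6=C7 alkene flanked by two identical (S)-chlorohydrins is C2-symmetric, and oxidative cyclisation from either hydroxyl forms ring B with its O–C7 bond and the C6 carbinol in one operation, leaving C2 as a chlorohydrin carbon and C11 as a chloromethyl group on ring B.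

## Logic of the disconnections

**27 ⇒ 26 ⇒ 25 (C1 oxidation level).** The carboxyl group is taken back to a primary alcohol and then to a hindered silyl ether. A carbonyl β to C3 cannot coexist with the basic peroxide closure, because a C3 sulfonate would eliminate. The gain is a C1 oxygen that is inert through all earlier steps. The demand is a final oxidation that is non-reducing, not strongly basic, and spares the diene.

**25 ⇒ 23 ⇒ 22 ⇒ 21 (O–C3 and O–C6).** Both peroxide C–O bonds are cut, giving a 1,4-bis-sulfonate and behind it a C3,C6-diol carried as two acid-labile silyl ethers. The fragile ring is replaced by two carbinols, each of configuration opposite to the peroxide carbon it becomes. The forward step needs two clean inversions, the second at hindered C6 made intramolecular (6-exo-tet), and no carbanion chemistry afterwards.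

**21 ⇒ 13 + 19, through 20 (C11–C12).** The side chain is cut next to the halomethyl carbon that the symmetric design leaves on ring B. This makes the route convergent and keeps the triene out of all earlier chemistry. The demand is a substitution at a β-oxygenated primary carbon; the polarity must be electrophile at C11 and nucleophile at C12, since a metal at C11 would eliminate the ring oxygen.

**19 ⇒ 18 ⇒ 17 ⇒ 15 + 16, and 15 ⇒ 14 (C18–C19).** The Z,Z-diene is traced to a 1,3-diyne, cut at its central sp–sp bond into two simple terminal alkynes. Both alkene geometries then come from one cis-reduction. That reduction must act only on conjugated triple bonds and leave the terminal alkene.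

**13 ⇒ 12 ⇒ 10 ⇒ 8 (halogen exchange, protecting pattern, C1–C2).** The iodide goes back to the chloride, the three silyl ethers to a diol, and the C1–C2 bond is cut by opening a C2–C3 epoxide with a hydroxymethyl anion equivalent. C2 is the other halomethyl carbon and becomes electrophilic once its neighbouring hydroxyl closes onto it. The C11 chloride must stay inert to the copper-catalysed opening, and the C6 hydroxyl must be capped so it cannot attack the epoxide.

**8 ⇒ 6, through 7 (epoxide O–C2).** The epoxide is the internal ether of the C2–C3 chlorohydrin. Only this chloride has a neighbouring hydroxyl, so the two chain ends, identical before the key step, are addressed separately without any selective reagent.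

**6 ⇒ 4, through 5 (O–C7 and C6–O; key step).** Ring B and the C6 hydroxyl are removed together, giving the C2-symmetric E-alkene diol. This cut is chosen because it alone creates the contiguous C6/C7 pair, closes ring B trans to the existing C10 centre and desymmetrises the chain. The forward step needs syn addition, trans ring closure and a geometrically pure E-alkene.

**4 ⇒ 3 + 3 (C6=C7).** The alkene is cut into two identical terminal alkenes, so one building block serves both halves. Metathesis equilibration cannot give a single geometry, so the Z isomer must be removed at this stage. Any minor enantiomer of 3 is diverted mainly into a meso-type diastereomer, which raises the enantiopurity of 4.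

**3 ⇒ 1 + 2 (C4–C5 and, in the twin, C8–C9).** The chlorohydrin is cut into the bought epoxide and an allyl nucleophile. The forward step must open the epoxide at its CH2 terminus and leave the chloride in place. Chloride is kept deliberately as the spectator: it does not coordinate rhenium, survives copper/Grignard chemistry, and is unmasked differently at the two ends.

## Other disconnections considered

**Alternative 1:** The cut is C4–C5, made as a C4=C5 alkene between two allylic carbinols (C3 and C6) tied together as a diphenylsilylene bis-ether. Forward, the acyclic bis-ether A2 would be closed by the second-generation Grubbs catalyst RuCl2(=CHPh)(PCy3)(H2IMes) to the seven-membered dioxasilepine A1. Removal of silicon and saturation of the ring alkene would then give a C3,C6-diol of the same configuration as 22.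
- In its favour: the union is convergent, the tether turns an unselective cross-metathesis into a ring closure, and alkene geometry is irrelevant because the double bond is reduced afterwards. Both carbinol centres exist before the key step, so the step creates no stereochemistry; on reliability of the key bond formation this plan is the better one.
- Against it here: each half of A2 carries a carbinol centre that must be set separately, and the C6 centre next to ring B must be made threo by its own diastereoselective step. The mixed bis-ether needs two sequential silylations through a moisture-sensitive chlorosilane. Most seriously, C4=C5 must be saturated while no other alkene is present, so A1 carries only a C11–C17 chain ending in a protected alcohol and the whole C17–C24 triene must be added later.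
- Comparison: structurally it treats C3 and C6 as unrelated and ignores the two-fold symmetry. Mechanistically it rests on a well-behaved ring-closing metathesis instead of a less common oxo-metal cyclisation. In step economy it should be clearly longer, since its key step delivers neither ring B nor a stereocentre. It equals the chosen plan in converging on the same bis-sulfonate/peroxide closure.

**Alternative 2:** The cut removes both peroxide C–O bonds (O–C3, O–C6). Forward, the bis-mesylate A4 would react with basic hydrogen peroxide, first at C3 and then intramolecularly at C6, to give the silyl-protected dioxane A3.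
- In its favour: every C–C bond and carbon stereocentre is in place before the fragile ring appears, the closure is stereospecific (two inversions), and the peroxide then faces only two further steps.
- Against it as the organising step: it simplifies no carbon skeleton and creates no stereocentre, so it does not say how the diol with four oxygenated centres and ring B is obtained. The substitution at C6 is hindered and competes with elimination. C1 must be carried as a base-stable ether and oxidised after the peroxide exists.
- Comparison: this closure is the end-game of the chosen plan, not a rival; step 15 is the same reaction on 23, so on this bond-forming event the two are equal. The tert-butyldimethylsilyl ether of A3 should be easier to remove than the triisopropylsilyl ether of 25, a small point for the alternative, paid for by lower tolerance of the basic peroxide medium and of the acid step 13. The difference is where the strategic weight lies: step 3 makes a ring, two stereocentres and the differentiation of the chain ends, whereas this step only transfers stereochemistry.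

**Alternative 3:** The cuts are O–C10 and C10–C11 of ring B. Forward, the diazoketone A6, an O-allyl ether derived from (S)-malic acid A7, would be decomposed by Cu(acac)2. The copper carbenoid at C10 would be trapped by the ether oxygen as a cyclic oxonium ylide, and [2,3]-shift of the allyl group from oxygen to C10 would give the trans furanone A5.
- In its favour: ring B closes and C10–C11 forms in one step with the trans relationship under well-understood control, and the chiral source is very cheap. The allyl group lets the side chain grow by alkene chemistry and avoids substitution at the β-oxygenated C11 carbon; on that point the alternative is better than the chosen plan, whose step 12 is among its weakest.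
- Against it here: the C9 carbonyl is surplus and would cost a reduction–deoxygenation sequence. The diazoketone needs diazomethane or a surrogate, which conflicts with a safe route. The key step sets only C10 relative to C7, so C6 and C3 each still need a separate stereoselective operation, and only C6–C13 of the 24 carbons are present afterwards.
- Comparison: mechanistically both key steps use a cyclic transition state to place the ring substituents trans, and the ylide rearrangement is at least the equal of the rhenium cyclisation in predictability. Structurally it addresses only ring B, while the chosen step also delivers C6 and, through the twin building block, C3. In step economy the chosen plan should be much shorter.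

Key step: step 3

Remark: atom numbers C1–C24 are those of the target acid (C1 = carboxyl carbon); operations run in one flask without isolating the intermediate are counted as one step.

## Route

Step 1
Reactants: 1 (S)-epichlorohydrin [(2S)-2-(chloromethyl)oxirane]; 2 allylmagnesium chloride
Product: 3 (2S)-1-chlorohex-5-en-2-ol
Conditions: CuI (10 mol %), THF, −40 → −20 °C; aq. NH4Cl
Reagents that add atoms: none
Why: Copper-catalysed Grignard opening of the epoxide at its unsubstituted carbon (SN2) is faster than attack at the chloromethyl group, so the C–O stereocentre of 1 passes unchanged into the chlorohydrin; low temperature prevents the magnesium alkoxide from closing to a new epoxide.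

Step 2
Reactants: 3 (2S)-1-chlorohex-5-en-2-ol (two molecules)
Product: 4 (2S,5E,9S)-1,10-dichlorodec-5-ene-2,9-diol
Conditions: second-generation Grubbs catalyst RuCl2(=CHPh)(PCy3)(H2IMes) (2 mol %), 1,4-benzoquinone (10 mol %), CH2Cl2, 40 °C, argon sweep; chromatography on AgNO3-impregnated silica to remove the Z isomer
Reagents that add atoms: none
Why: Olefin self-metathesis of a terminal alkene remote from the free hydroxyl; loss of ethene drives it and secondary metathesis equilibrates towards the more stable E isomer, while benzoquinone suppresses hydride-induced alkene migration. The minor Z isomer must be removed here, because syn addition to it in step 3 would lead into the erythro series.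

Step 3
Reactants: 4 (2S,5E,9S)-1,10-dichlorodec-5-ene-2,9-diol
Product: 6 (1S,4S)-5-chloro-1-[(2S,5S)-5-(chloromethyl)oxolan-2-yl]pentane-1,4-diol, via perrhenate monoester 5 (not isolated)
Conditions: Re2O7 (2.5 equiv), (CF3CO)2O, THF, rt, then evaporation; 4, (CF3CO)2O, CH2Cl2, 0 °C → rt; aq. NaHCO3/MeOH work-up
Reagents that add atoms: dirhenium heptoxide, O=[Re](=O)(=O)O[Re](=O)(=O)=O
Why: Either homotopic hydroxyl of 4 is converted by trifluoroacetyl perrhenate into the alkyl perrhenate 5, whose O=Re–OR unit adds suprafacially across C6=C7 (formally a [3+2] addition) so that the alkoxide oxygen bonds to C7 and an oxo oxygen to C6; hydrolysis of the resulting pentavalent rhenium alkoxide on work-up releases 6. The closest known reaction type is the rhenium oxide-mediated syn-oxidative cyclisation of 5-hydroxyalkenes to trans-2,5-disubstituted tetrahydrofuran carbinols. Ring B closes in the 5-exo-trig mode. C7 is set relative to the bought C10 centre by the cyclic transition state, in which the chloromethyl-bearing carbon and the alkene substituent avoid the rhenium oxo ligands and end up trans across the ring. C6 is set relative to C7 by the syn stereospecificity of the addition together with the E geometry, which gives the threo pair. The step needs trans over cis closure and clean syn addition, but no site selectivity, because the C2 axis makes the two hydroxyls and the two alkene carbons equivalent, and over-reaction is impossible once the only alkene is consumed. The chloromethyl groups are non-coordinating spectators and should not draw rhenium into a chelated, cis-selective pathway; any perrhenate or trifluoroacetate ester on the second hydroxyl is cleaved in the bicarbonate work-up.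

Step 4
Reactants: 6 (1S,4S)-5-chloro-1-[(2S,5S)-5-(chloromethyl)oxolan-2-yl]pentane-1,4-diol
Product: 8 {(1S)-1-[(2S,5S)-5-(chloromethyl)oxolan-2-yl]-3-[(2S)-oxiran-2-yl]propoxy}triethylsilane, via epoxy alcohol 7 (not isolated)
Conditions: K2CO3, MeOH, 0 °C; filter, concentrate; then Et3SiCl, imidazole, CH2Cl2, 0 °C
Reagents that add atoms: chlorotriethylsilane, CC[Si](Cl)(CC)CC
Why: Intramolecular Williamson closure (3-exo-tet) of the chlorohydrin leaves C3 untouched, while the C11 chloride, which has no neighbouring hydroxyl, stays. Silylating the C6 hydroxyl at once, without chromatography of 7, removes the risk of its 5-exo attack on the epoxide.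

Step 5
Reactants: 8 {(1S)-1-[(2S,5S)-5-(chloromethyl)oxolan-2-yl]-3-[(2S)-oxiran-2-yl]propoxy}triethylsilane
Product: 10 (3S,6S)-6-[(2S,5S)-5-(chloromethyl)oxolan-2-yl]-6-(triethylsilyloxy)hexane-1,3-diol, via hydroxy silane 9 (not isolated)
Conditions: (i-PrO)Me2SiCH2MgCl (from (i-PrO)Me2SiCH2Cl, Mg, THF), CuI (10 mol %), THF, −30 → 0 °C; then KF, KHCO3, 30% H2O2, THF/MeOH, rt
Reagents that add atoms: (chloromethyl)dimethyl(propan-2-yloxy)silane (used as its Grignard reagent; supplies C1), ClC[Si](C)(C)OC(C)C; hydrogen peroxide (supplies the C1 oxygen), OO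
Why: Copper-catalysed SN2 opening of the terminal epoxide at C2 by the silylmethyl Grignard reagent (a hydroxymethyl anion equivalent) forms C1–C2 without touching C3, and Tamao oxidation then converts C–Si into the C1 hydroxyl. Alkyl chlorides do not couple under these conditions, so C11–Cl survives; any C6 silyl ether lost to fluoride is restored in step 6.

Step 6
Reactants: 10 (3S,6S)-6-[(2S,5S)-5-(chloromethyl)oxolan-2-yl]-6-(triethylsilyloxy)hexane-1,3-diol
Product: 12 (2S,5S)-2-(chloromethyl)-5-[(1S,4S)-1,4-bis(triethylsilyloxy)-6-(triisopropylsilyloxy)hexyl]oxolane, via C1 silyl ether 11 (not isolated)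
Conditions: i-Pr3SiCl, imidazole, DMF, 0 °C → rt; then Et3SiCl, rt
Reagents that add atoms: chlorotri(propan-2-yl)silane, CC(C)[Si](Cl)(C(C)C)C(C)C; chlorotriethylsilane, CC[Si](Cl)(CC)CC
Why: The bulky triisopropylsilyl chloride silylates only the primary C1 hydroxyl, after which triethylsilyl chloride caps the secondary C3 hydroxyl in the same flask. The C1 group is chosen to outlast the later acid cleavage of both triethylsilyl ethers and the basic peroxide medium.

Step 7
Reactants: 12 (2S,5S)-2-(chloromethyl)-5-[(1S,4S)-1,4-bis(triethylsilyloxy)-6-(triisopropylsilyloxy)hexyl]oxolane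
Product: 13 (2S,5S)-2-(iodomethyl)-5-[(1S,4S)-1,4-bis(triethylsilyloxy)-6-(triisopropylsilyloxy)hexyl]oxolane
Conditions: NaI, NaHCO3, butan-2-one, reflux
Reagents that add atoms: sodium iodide, [Na+].[I-]
Why: Finkelstein exchange (SN2, driven by precipitation of NaCl) converts the inert chloride into the iodide needed for coupling. The β-oxygen slows the substitution, hence the boiling ketone; NaHCO3 protects the silyl ethers from traces of HI.

Step 8
Reactants: 14 hept-6-yn-1-ol
Product: 15 7-bromohept-6-yn-1-ol
Conditions: N-bromosuccinimide, AgNO3 (10 mol %), acetone, rt, dark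
Reagents that add atoms: N-bromosuccinimide, O=C1CCC(=O)N1Br
Why: Silver-catalysed electrophilic bromination of the terminal alkyne gives the 1-bromoalkyne; the primary alcohol does not interfere, and the less volatile of the two alkynes is the one brominated.

Step 9
Reactants: 15 7-bromohept-6-yn-1-ol; 16 hex-5-en-1-yne
Product: 17 tridec-12-ene-6,8-diyn-1-ol
Conditions: CuCl (5 mol %), NH2OH·HCl, 30% aq. n-BuNH2, Et2O, 0 °C → rt
Reagents that add atoms: none
Why: Cadiot–Chodkiewicz coupling: the alkynylcopper species formed from 16 and CuCl couples with bromoalkyne 15 to give the unsymmetrical 1,3-diyne (C18–C19 bond). NH2OH·HCl keeps copper monovalent so that oxidative homocoupling is suppressed.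

Step 10
Reactants: 17 tridec-12-ene-6,8-diyn-1-ol
Product: 18 (6Z,8Z)-trideca-6,8,12-trien-1-ol
Conditions: Zn dust activated with Cu(OAc)2 and AgNO3, MeOH/H2O (1:1), 45 °C
Reagents that add atoms: none
Why: Activated zinc (Boland reduction) delivers hydrogen cis only to conjugated triple bonds, so both alkynes of the diyne become Z alkenes while the isolated terminal alkene is untouched.

Step 11
Reactants: 18 (6Z,8Z)-trideca-6,8,12-trien-1-ol
Product: 19 (5Z,7Z)-13-bromotrideca-1,5,7-triene
Conditions: CBr4, PPh3, CH2Cl2, 0 °C
Reagents that add atoms: tetrabromomethane, BrC(Br)(Br)Br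
Why: Appel reaction: bromide displaces the alkoxyphosphonium group at the primary carbon under neutral conditions that should not isomerise the Z,Z-diene.

Step 12
Reactants: 13 (2S,5S)-2-(iodomethyl)-5-[(1S,4S)-1,4-bis(triethylsilyloxy)-6-(triisopropylsilyloxy)hexyl]oxolane; 19 (5Z,7Z)-13-bromotrideca-1,5,7-triene
Product: 21 (2R,5S)-2-[(7Z,9Z)-tetradeca-7,9,13-trien-1-yl]-5-[(1S,4S)-1,4-bis(triethylsilyloxy)-6-(triisopropylsilyloxy)hexyl]oxolane, via Grignard reagent 20 (not isolated)
Conditions: 19, Mg, THF, rt; then 13, Li2CuCl4 (5 mol %), THF/NMP, −20 → 0 °C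
Reagents that add atoms: none
Why: Copper-catalysed alkyl–alkyl Grignard cross-coupling: the alkylcuprate formed from 20 and Li2CuCl4 displaces iodide at primary C11 (SN2) and forms C11–C12. The polarity is chosen so that no organometallic arises at C11, where β-elimination of the ring oxygen would follow; the silyl ethers are inert.

Step 13
Reactants: 21 (2R,5S)-2-[(7Z,9Z)-tetradeca-7,9,13-trien-1-yl]-5-[(1S,4S)-1,4-bis(triethylsilyloxy)-6-(triisopropylsilyloxy)hexyl]oxolane
Product: 22 (3S,6S)-6-{(2S,5R)-5-[(7Z,9Z)-tetradeca-7,9,13-trien-1-yl]oxolan-2-yl}-1-(triisopropylsilyloxy)hexane-3,6-diol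
Conditions: pyridinium p-toluenesulfonate (cat.), MeOH/CH2Cl2, 0 °C → rt
Reagents that add atoms: none
Why: Acid-catalysed methanolysis removes the two secondary triethylsilyl ethers much faster than the hindered primary triisopropylsilyl ether, and the mild acid should leave the diene alone.

Step 14
Reactants: 22 (3S,6S)-6-{(2S,5R)-5-[(7Z,9Z)-tetradeca-7,9,13-trien-1-yl]oxolan-2-yl}-1-(triisopropylsilyloxy)hexane-3,6-diol
Product: 23 (3S,6S)-6-{(2S,5R)-5-[(7Z,9Z)-tetradeca-7,9,13-trien-1-yl]oxolan-2-yl}-1-(triisopropylsilyloxy)hexane-3,6-diyl dimethanesulfonate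
Conditions: MsCl, Et3N, CH2Cl2, −10 → 0 °C
Reagents that add atoms: methanesulfonyl chloride, CS(=O)(=O)Cl
Why: O-Sulfonylation proceeds with retention at C3 and C6 and installs both leaving groups; the bis-mesylate is used without delay.

Step 15
Reactants: 23 (3S,6S)-6-{(2S,5R)-5-[(7Z,9Z)-tetradeca-7,9,13-trien-1-yl]oxolan-2-yl}-1-(triisopropylsilyloxy)hexane-3,6-diyl dimethanesulfonate
Product: 25 triisopropyl{2-[(3R,6R)-6-{(2S,5R)-5-[(7Z,9Z)-tetradeca-7,9,13-trien-1-yl]oxolan-2-yl}-1,2-dioxan-3-yl]ethoxy}silane, via C3 hydroperoxide 24 (not isolated)
Conditions: 30% aq. H2O2, KOH, MeOH/THF, 0 °C → rt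
Reagents that add atoms: hydrogen peroxide, OO
Why: Two successive SN2 displacements by hydroperoxide: the intermolecular one at the less hindered C3 mesylate gives 24 with inversion, and its anion then closes ring A by 6-exo-tet displacement at C6, again with inversion, so the (3S,6S) diol configuration becomes the (3R,6R) trans-dioxane. This is the classical synthesis of dialkyl peroxides from sulfonates and basic hydrogen peroxide, used twice.

Step 16
Reactants: 25 triisopropyl{2-[(3R,6R)-6-{(2S,5R)-5-[(7Z,9Z)-tetradeca-7,9,13-trien-1-yl]oxolan-2-yl}-1,2-dioxan-3-yl]ethoxy}silane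
Product: 26 2-[(3R,6R)-6-{(2S,5R)-5-[(7Z,9Z)-tetradeca-7,9,13-trien-1-yl]oxolan-2-yl}-1,2-dioxan-3-yl]ethan-1-ol
Conditions: HF·pyridine, pyridine, THF, 0 °C → rt
Reagents that add atoms: none
Why: Fluoride cleaves the Si–O bond under buffered, weakly acidic conditions, which avoids base-induced (Kornblum–DeLaMare type) cleavage of the peroxide.

Step 17
Reactants: 26 2-[(3R,6R)-6-{(2S,5R)-5-[(7Z,9Z)-tetradeca-7,9,13-trien-1-yl]oxolan-2-yl}-1,2-dioxan-3-yl]ethan-1-ol
Product: 27 2-[(3R,6R)-6-{(2S,5R)-5-[(7Z,9Z)-tetradeca-7,9,13-trien-1-yl]oxolan-2-yl}-1,2-dioxan-3-yl]acetic acid (target)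
Conditions: TEMPO (20 mol %), PhI(OAc)2, MeCN/H2O (1:1), rt
Reagents that add atoms: water, O
Why: Oxoammonium-mediated oxidation takes the primary alcohol to the aldehyde and, through its hydrate in the aqueous medium, on to the carboxylic acid. The medium is slightly acidic and non-reducing, so the peroxide and the Z,Z-diene should survive.

## Compound list

1 | (S)-epichlorohydrin [(2S)-2-(chloromethyl)oxirane] | ClC[C@@H]1CO1 | starting material
2 | allylmagnesium chloride | C=CC[Mg]Cl | starting material
3 | (2S)-1-chlorohex-5-en-2-ol | ClC[C@@H](O)CCC=C | intermediate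
4 | (2S,5E,9S)-1,10-dichlorodec-5-ene-2,9-diol | ClC[C@@H](O)CC/C=C/CC[C@H](O)CCl | intermediate
5 | (2S,5E,9S)-1,10-dichloro-9-hydroxydec-5-en-2-yl perrhenate | ClC[C@@H](O[Re](=O)(=O)=O)CC/C=C/CC[C@H](O)CCl | intermediate (not isolated)
6 | (1S,4S)-5-chloro-1-[(2S,5S)-5-(chloromethyl)oxolan-2-yl]pentane-1,4-diol | ClC[C@@H]1CC[C@@H]([C@@H](O)CC[C@H](O)CCl)O1 | intermediate
7 | (1S)-1-[(2S,5S)-5-(chloromethyl)oxolan-2-yl]-3-[(2S)-oxiran-2-yl]propan-1-ol | ClC[C@@H]1CC[C@@H]([C@@H](O)CC[C@H]2CO2)O1 | intermediate (not isolated)
8 | {(1S)-1-[(2S,5S)-5-(chloromethyl)oxolan-2-yl]-3-[(2S)-oxiran-2-yl]propoxy}triethylsilane | ClC[C@@H]1CC[C@@H]([C@@H](O[Si](CC)(CC)CC)CC[C@H]2CO2)O1 | intermediate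
9 | (3S,6S)-6-[(2S,5S)-5-(chloromethyl)oxolan-2-yl]-1-[dimethyl(propan-2-yloxy)silyl]-6-(triethylsilyloxy)hexan-3-ol | ClC[C@@H]1CC[C@@H]([C@@H](O[Si](CC)(CC)CC)CC[C@H](O)CC[Si](C)(C)OC(C)C)O1 | intermediate (not isolated)
10 | (3S,6S)-6-[(2S,5S)-5-(chloromethyl)oxolan-2-yl]-6-(triethylsilyloxy)hexane-1,3-diol | ClC[C@@H]1CC[C@@H]([C@@H](O[Si](CC)(CC)CC)CC[C@H](O)CCO)O1 | intermediate
11 | (3S,6S)-6-[(2S,5S)-5-(chloromethyl)oxolan-2-yl]-6-(triethylsilyloxy)-1-(triisopropylsilyloxy)hexan-3-ol | ClC[C@@H]1CC[C@@H]([C@@H](O[Si](CC)(CC)CC)CC[C@H](O)CCO[Si](C(C)C)(C(C)C)C(C)C)O1 | intermediate (not isolated)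
12 | (2S,5S)-2-(chloromethyl)-5-[(1S,4S)-1,4-bis(triethylsilyloxy)-6-(triisopropylsilyloxy)hexyl]oxolane | ClC[C@@H]1CC[C@@H]([C@@H](O[Si](CC)(CC)CC)CC[C@H](O[Si](CC)(CC)CC)CCO[Si](C(C)C)(C(C)C)C(C)C)O1 | intermediate
13 | (2S,5S)-2-(iodomethyl)-5-[(1S,4S)-1,4-bis(triethylsilyloxy)-6-(triisopropylsilyloxy)hexyl]oxolane | IC[C@@H]1CC[C@@H]([C@@H](O[Si](CC)(CC)CC)CC[C@H](O[Si](CC)(CC)CC)CCO[Si](C(C)C)(C(C)C)C(C)C)O1 | intermediate
14 | hept-6-yn-1-ol | C#CCCCCCO | starting material
15 | 7-bromohept-6-yn-1-ol | OCCCCCC#CBr | intermediate
16 | hex-5-en-1-yne | C#CCCC=C | starting material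
17 | tridec-12-ene-6,8-diyn-1-ol | OCCCCCC#CC#CCCC=C | intermediate
18 | (6Z,8Z)-trideca-6,8,12-trien-1-ol | OCCCCC/C=C\C=C/CCC=C | intermediate
19 | (5Z,7Z)-13-bromotrideca-1,5,7-triene | BrCCCCC/C=C\C=C/CCC=C | intermediate
20 | [(6Z,8Z)-trideca-6,8,12-trien-1-yl]magnesium bromide | Br[Mg]CCCCC/C=C\C=C/CCC=C | intermediate (not isolated)
21 | (2R,5S)-2-[(7Z,9Z)-tetradeca-7,9,13-trien-1-yl]-5-[(1S,4S)-1,4-bis(triethylsilyloxy)-6-(triisopropylsilyloxy)hexyl]oxolane | C=CCC/C=C\C=C/CCCCCC[C@@H]1CC[C@@H]([C@@H](O[Si](CC)(CC)CC)CC[C@H](O[Si](CC)(CC)CC)CCO[Si](C(C)C)(C(C)C)C(C)C)O1 | intermediate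
22 | (3S,6S)-6-{(2S,5R)-5-[(7Z,9Z)-tetradeca-7,9,13-trien-1-yl]oxolan-2-yl}-1-(triisopropylsilyloxy)hexane-3,6-diol | C=CCC/C=C\C=C/CCCCCC[C@@H]1CC[C@@H]([C@@H](O)CC[C@H](O)CCO[Si](C(C)C)(C(C)C)C(C)C)O1 | intermediate
23 | (3S,6S)-6-{(2S,5R)-5-[(7Z,9Z)-tetradeca-7,9,13-trien-1-yl]oxolan-2-yl}-1-(triisopropylsilyloxy)hexane-3,6-diyl dimethanesulfonate | C=CCC/C=C\C=C/CCCCCC[C@@H]1CC[C@@H]([C@@H](OS(C)(=O)=O)CC[C@H](OS(C)(=O)=O)CCO[Si](C(C)C)(C(C)C)C(C)C)O1 | intermediate
24 | (1S,4R)-4-hydroperoxy-1-{(2S,5R)-5-[(7Z,9Z)-tetradeca-7,9,13-trien-1-yl]oxolan-2-yl}-6-(triisopropylsilyloxy)hexyl methanesulfonate | C=CCC/C=C\C=C/CCCCCC[C@@H]1CC[C@@H]([C@@H](OS(C)(=O)=O)CC[C@@H](OO)CCO[Si](C(C)C)(C(C)C)C(C)C)O1 | intermediate (not isolated)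
25 | triisopropyl{2-[(3R,6R)-6-{(2S,5R)-5-[(7Z,9Z)-tetradeca-7,9,13-trien-1-yl]oxolan-2-yl}-1,2-dioxan-3-yl]ethoxy}silane | C=CCC/C=C\C=C/CCCCCC[C@@H]1CC[C@@H]([C@H]2CC[C@H](CCO[Si](C(C)C)(C(C)C)C(C)C)OO2)O1 | intermediate
26 | 2-[(3R,6R)-6-{(2S,5R)-5-[(7Z,9Z)-tetradeca-7,9,13-trien-1-yl]oxolan-2-yl}-1,2-dioxan-3-yl]ethan-1-ol | C=CCC/C=C\C=C/CCCCCC[C@@H]1CC[C@@H]([C@H]2CC[C@H](CCO)OO2)O1 | intermediate
27 | 2-[(3R,6R)-6-{(2S,5R)-5-[(7Z,9Z)-tetradeca-7,9,13-trien-1-yl]oxolan-2-yl}-1,2-dioxan-3-yl]acetic acid | C=CCC/C=C\C=C/CCCCCC[C@@H]1CC[C@@H]([C@H]2CC[C@H](CC(=O)O)OO2)O1 | target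

## Step count and least certain steps

Total: 17 steps. Longest linear sequence: 13 steps (steps 1–7 and 12–17); the side chain (steps 8–11) joins at step 12.

**Step 3 (key step).** The most likely failure is loss of trans selectivity or of material through the second, non-cyclising hydroxyl. It can take up a second rhenium, be trifluoroacetylated, or coordinate to the metal of the reacting perrhenate and open a chelated path to the cis ring; the electron-poor chlorohydrin oxygen may also make ester formation slow. The fallback desymmetrises by protection instead of by the cyclisation itself. It sets out from 4, which is treated with one equivalent of t-BuPh2SiCl and imidazole to give (2S,5E,9S)-9-(tert-butyldiphenylsilyloxy)-1,10-dichlorodec-5-en-2-ol F1 (statistical; unreacted 4 is recycled). F1 is cyclised with the same rhenium reagent to (1S,4S)-4-(tert-butyldiphenylsilyloxy)-5-chloro-1-[(2S,5S)-5-(chloromethyl)oxolan-2-yl]pentan-1-ol F2. Bu4NF buffered with acetic acid, so that the freed chlorohydrin does not close, then returns the route to 6.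

**Step 15.** Elimination of the C6 mesylate (flanked by ring B, with a β-oxygen that retards substitution), participation of the ring oxygen, or base-induced breakdown of hydroperoxide 24 before it cyclises can each divert the double displacement. A second intermolecular attack giving a bis-hydroperoxide is a further drain. The fallback is stepwise, with a protected hydroperoxide, and sets out from 23. Tetrahydropyran-2-yl hydroperoxide with CsOH·H2O in DMF should displace only the more accessible C3 mesylate to give (1S,4R)-4-(oxan-2-ylperoxy)-1-{(2S,5R)-5-[(7Z,9Z)-tetradeca-7,9,13-trien-1-yl]oxolan-2-yl}-6-(triisopropylsilyloxy)hexyl methanesulfonate F3. Brief acid methanolysis (cat. TsOH, MeOH, 0 °C) frees 24, now isolated, and KOt-Bu with 18-crown-6 in dilute THF closes it to 25, where the route is rejoined.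

**Step 12.** Iodine–magnesium exchange at C11 followed by β-elimination of the ring oxygen (ring opening), sluggish substitution at the β-oxygenated carbon, and homocoupling of 20 are the likely losses. The fallback replaces cuprate substitution by sulfone alkylation and sets out from 19 and 13. PhSO2Na in DMF converts 19 into [(6Z,8Z)-trideca-6,8,12-trien-1-ylsulfonyl]benzene F4. Its lithio derivative (n-BuLi, THF/DMPU, −78 °C) alkylates 13 to give the C12 phenylsulfonyl derivative of 21, F5 (both C12 epimers). Mg in MeOH removes the sulfonyl group and returns the route to 21; any triethylsilyl ether lost there does not matter, since step 13 removes both.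

**Step 2.** The metathesis equilibrium cannot give a single geometry, and incomplete removal of the Z isomer would carry a diastereomer through the whole route; alkene migration by ruthenium hydrides would give chain-shortened dimers. The fallback destroys the Z isomer kinetically instead of separating it, and sets out from the crude mixture of 4 and its Z isomer (2S,5Z,9S)-1,10-dichlorodec-5-ene-2,9-diol F6. The mixture is exposed to ethene with the Z-selective cyclometalated ruthenium nitrato alkylidene Ru(NO3)(=CH-C6H4-2-Oi-Pr)(L), where L is 1-(adamantan-1-yl)-3-(2,6-diisopropylphenyl)imidazolin-2-ylidene bound through the carbene carbon and an adamantyl carbon. This should cleave F6 back to 3, which is recycled into step 2, and leave 4, the point of return.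

## Further compounds

F1 | step 3 | (2S,5E,9S)-9-(tert-butyldiphenylsilyloxy)-1,10-dichlorodec-5-en-2-ol | ClC[C@@H](O)CC/C=C/CC[C@H](O[Si](c1ccccc1)(c1ccccc1)C(C)(C)C)CCl
F2 | step 3 | (1S,4S)-4-(tert-butyldiphenylsilyloxy)-5-chloro-1-[(2S,5S)-5-(chloromethyl)oxolan-2-yl]pentan-1-ol | ClC[C@@H]1CC[C@@H]([C@@H](O)CC[C@H](O[Si](c2ccccc2)(c2ccccc2)C(C)(C)C)CCl)O1
F3 | step 15 | (1S,4R)-4-(oxan-2-ylperoxy)-1-{(2S,5R)-5-[(7Z,9Z)-tetradeca-7,9,13-trien-1-yl]oxolan-2-yl}-6-(triisopropylsilyloxy)hexyl methanesulfonate | C=CCC/C=C\C=C/CCCCCC[C@@H]1CC[C@@H]([C@@H](OS(C)(=O)=O)CC[C@@H](OOC2CCCCO2)CCO[Si](C(C)C)(C(C)C)C(C)C)O1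
F4 | step 12 | [(6Z,8Z)-trideca-6,8,12-trien-1-ylsulfonyl]benzene | O=S(=O)(CCCCC/C=C\C=C/CCC=C)c1ccccc1
F5 | step 12 | C12 phenylsulfonyl derivative of 21 (both C12 epimers) | C=CCC/C=C\C=C/CCCCC(C[C@@H]1CC[C@@H]([C@@H](O[Si](CC)(CC)CC)CC[C@H](O[Si](CC)(CC)CC)CCO[Si](C(C)C)(C(C)C)C(C)C)O1)S(=O)(=O)c1ccccc1
F6 | step 2 | (2S,5Z,9S)-1,10-dichlorodec-5-ene-2,9-diol | ClC[C@@H](O)CC/C=C\CC[C@H](O)CCl
A1 | alternative 1 | Z-configured 2,2-diphenyl-4,7-dihydro-1,3,2-dioxasilepine spanning C3–C6, with the 2-(tert-butyldiphenylsilyloxy)ethyl arm on C3 and, on C6, trans ring B carrying a 7-(4-methoxybenzyloxy)heptyl chain | COc1ccc(COCCCCCCC[C@@H]2CC[C@@H]([C@@H]3C=C[C@@H](CCO[Si](c4ccccc4)(c4ccccc4)C(C)(C)C)O[Si](c4ccccc4)(c4ccccc4)O3)O2)cc1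
A2 | alternative 1 | acyclic diphenylsilylene bis-ether of the C3 and C6 vinyl carbinols (metathesis precursor of A1) | COc1ccc(COCCCCCCC[C@@H]2CC[C@@H]([C@H](C=C)O[Si](c3ccccc3)(c3ccccc3)O[C@@H](C=C)CCO[Si](c3ccccc3)(c3ccccc3)C(C)(C)C)O2)cc1
A3 | alternative 2 | C1 tert-butyldimethylsilyl ether of the reduced target (trans-dioxane closed) | C=CCC/C=C\C=C/CCCCCC[C@@H]1CC[C@@H]([C@H]2CC[C@H](CCO[Si](C)(C)C(C)(C)C)OO2)O1
A4 | alternative 2 | (3S,6S)-bis-mesylate carrying the C1 tert-butyldimethylsilyl ether (precursor of A3) | C=CCC/C=C\C=C/CCCCCC[C@@H]1CC[C@@H]([C@@H](OS(C)(=O)=O)CC[C@H](OS(C)(=O)=O)CCO[Si](C)(C)C(C)(C)C)O1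
A5 | alternative 3 | trans-2-allyl-5-[(tert-butyldiphenylsilyloxy)methyl]dihydrofuran-3(2H)-one (C6–C13) | C=CC[C@@H]1C(=O)C[C@@H](CO[Si](c2ccccc2)(c2ccccc2)C(C)(C)C)O1
A6 | alternative 3 | (4S)-4-(allyloxy)-5-(tert-butyldiphenylsilyloxy)-1-diazopentan-2-one | [N-]=[N+]=CC(=O)C[C@H](OCC=C)CO[Si](c1ccccc1)(c1ccccc1)C(C)(C)C
A7 | alternative 3 | (S)-malic acid | O=C(O)C[C@H](O)C(=O)O
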